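On warming from −5 °C to 25 °C, the ring closure G → E speeds up 51-fold, faster than the capture G + E → G.E at 12-fold, and my choice of the next run hung on that gap.

    J ⇌ E, rate k1*(cs1 - [E]) while solid is left; crystals form when [E] > cs1 (cs1 = 0.057 M, k1 = 0.28 s⁻¹)
    G + G ⇌ G2 (K2 = 1.1 M⁻¹, k2 = 0.092 M⁻¹ s⁻¹, Ea2 = 61.0 kJ mol⁻¹, ΔH2 = −23.0 kJ mol⁻¹)
    G + E → G.E (k3 = 0.98 M⁻¹ s⁻¹, Ea3 = 55.0 kJ mol⁻¹)
    G → E (k4 = 0.13 s⁻¹, Ea4 = 87.0 kJ mol⁻¹)
    (constants at 25 °C)

- epsilon: G 0.20 M; temperature 25 °C; time 80 s
- zeta: G 0.20 M; temperature −5 °C; time 80 s

- percentages count the G that a species holds: one G2 or G.E counts as two
- E is meant together with its J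
- for a step with 2 of a species take k times the square, and two of it per event
- solid, in amounts per volume of the solution: J
- the list of constants is for 25 °C, to be carried to other temperatures by the activation energies and enthalpies

1. the flask with the highest share of E in all that became E or G2 or G.E ("all alike" if they lie within 1.5 percentage points) (epsilon / zeta / all alike)
2. share of E in all that became E or G2 or G.E, epsilon
3. share of E in all that became E or G2 or G.E, zeta

I had to choose a temperature and a charge, so I looked for what bounds [E]. Ring closure made E at 0.13 s⁻¹ times [G], and capture spent it at 0.98 M⁻¹ s⁻¹ times [G][E]. Since [G] stands in both rates, dissolved [E] stops rising at their ratio 0.133 M, the balance concentration, which is the selectivity factor of the two paths of G written as a concentration.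

In epsilon this lay above the solubility 0.057 M, so crystals were possible. I set G2 aside and took crystallisation as instant. Integrating the two rates, saturation came after 0.0920 M of G had reacted, less than the charge of 0.20 M, so I expected crystals in epsilon. With [E] held at 0.057 M, each further G then added a net 39.9 % of an E, which gave epsilon a share of 50.0 %.

In zeta the balance concentration fell to 0.0313 M, below the solubility, so I expected no crystals and a late share near 15.6 %. At the start of zeta, ring closure took about half of the reacting G and G2 took the rest, and I expected capture to lower the share further. I therefore put zeta below epsilon, without a figure.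

A warm charge of 0.080 M, below 0.0920 M, should stay free of crystals. Starting from 0.0400 M and putting each answer back into the integrated balance, I got 0.0483 M, then 0.0509 M, or 63.6 % of the charge, more than 50.0 %. So I chose to stay warm and charge less.

The forecast gave epsilon, with 45 % for epsilon, below my figure, and 30 % for zeta, holding that “crystallisation holds dissolved E near its solubility limit”.

The simulation gave epsilon as the highest, with 47.5 % for epsilon and 29.5 % for zeta. Epsilon held 19.0 % of its charge as J at 80.0 s, and zeta held 0 %. Against the balance concentration of zeta, 15.6 % of its charge, its share left until 800 s was 15.8 %. The neighbour of epsilon charged with 0.080 M held 0 % as J and gave a share of 65.0 %.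

All constants are those of an exercise; the flask was simulated.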